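## Retrosynthetic overview

1. The target is traced back to the 8(14)-methylene-6,10-diketone **15** by removing the two angelates, the hydroxyl-directed C8–C9 epoxide and the two carbinol hydrogens at C6 and C10.
2. Key disconnection C7–C8 and C9–C10: **15** comes from the cis-fused bicyclic cyclopentane-1,3-dione **12** and allene by a de Mayo [2+2] photocycloaddition/retro-aldol, which expands ring A from five to seven members. The enabling feature is the C6(O)–C7–C8(CH3)–C9–C10(O) array of the seven-membered ring: a 1,5-dioxygenated chain whose central carbon carries the one-carbon branch, with the C8–C9 epoxide as a masked olefin.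
3. **12** comes from keto aldehyde **8**: ring B by an intramolecular aldol (C4–C5), then ring A by a Claisen condensation (C7–C10).
4. **8** comes from β-hydroxy ester **4** by a double Fráter–Seebach alkylation (quaternary C1 controlled by the C2 carbinol); **4** comes from ethyl (R)-4-chloro-3-hydroxybutanoate and an alkenyl Grignard reagent.
5. Ring order: cyclopentane ring B, cyclopentanedione ring A, ring expansion to the cycloheptane, epoxide last.

Key step: step 11

Remark on naming: all carbons carry the daucane numbers of the target. C1 is the ring-fusion carbon with methyl C15, C2–C4 lie in the five-membered ring (C4 bears isopropyl), C5 is the ring-fusion CH, C6–C10 lie in the seven-membered ring (C8 bears C14). α is the face of the C1 methyl group, β the opposite face. All bicyclic compounds have 1α-methyl, 5α-H (cis fusion) and 4α-isopropyl; TBS = tert-butyldimethylsilyl.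

Assumption: ethyl (R)-4-chloro-3-hydroxybutanoate and 2-bromo-3-methylbut-1-ene are taken as purchasable.

## Route

Step 1
Reactants: 1 ethyl (R)-4-chloro-3-hydroxybutanoate
Product: 2 ethyl (R)-3,4-epoxybutanoate
Conditions: Ag2O, Et2O, reflux, dark
Reagents that add atoms: none
Why: Silver-ion-assisted intramolecular Williamson etherification (3-exo-tet) should close the epoxide under non-basic conditions that avoid E1cB opening to the 4-hydroxycrotonate, and the carbinol stereocenter (future C2) is not touched.

Step 2
Reactants: 2 ethyl (R)-3,4-epoxybutanoate; 3 2-bromo-3-methylbut-1-ene (as its Grignard reagent)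
Product: 4 ethyl (3S)-3-hydroxy-6-methyl-5-methylideneheptanoate
Conditions: 3, Mg, THF; then CuI (10 mol%), 2, THF, −40 °C
Reagents that add atoms: none
Why: Copper-catalysed SN2 opening of the terminal epoxide by the alkenyl Grignard reagent at the unsubstituted carbon (the reaction type used on this epoxy ester with vinylmagnesium bromide) should form C3–C4 with C4 as a masked isopropyl ketone, the low temperature sparing the ester and the C2 configuration being unchanged.

Step 3
Reactants: 4 ethyl (3S)-3-hydroxy-6-methyl-5-methylideneheptanoate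
Product: 5 ethyl (2S,3S)-2-allyl-3-hydroxy-6-methyl-5-methylideneheptanoate
Conditions: LiN(iPr)2 (LDA, 2.2 equiv), THF, −78 to −20 °C; allyl bromide, −78 to −10 °C
Reagents that add atoms: allyl bromide, C=CCBr
Why: Fráter–Seebach alkylation, in which the lithium-chelated dianion (enolate bridged to the C2 alkoxide) is allylated on the face anti to the C3 chain, should give the 1,2-anti product.

Step 4
Reactants: 5 ethyl (2S,3S)-2-allyl-3-hydroxy-6-methyl-5-methylideneheptanoate
Product: 6 ethyl (2R,3S)-2-allyl-3-hydroxy-2,6-dimethyl-5-methylideneheptanoate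
Conditions: LiN(iPr)2 (LDA, 2.5 equiv), THF/DMPU, −78 to 0 °C; MeI
Reagents that add atoms: iodomethane, CI
Why: A second Fráter–Seebach alkylation of the now α-substituted chelated dianion should bring iodomethane in from the same face as the first electrophile, which sets the quaternary C1 stereocenter through the order of the two alkylations.

Step 5
Reactants: 6 ethyl (2R,3S)-2-allyl-3-hydroxy-2,6-dimethyl-5-methylideneheptanoate
Product: 7 ethyl (2R,3S)-2-allyl-3-(tert-butyldimethylsilyloxy)-2,6-dimethyl-5-methylideneheptanoate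
Conditions: TBSOTf, 2,6-lutidine, CH2Cl2, 0 °C to rt
Reagents that add atoms: tert-butyldimethylsilyl trifluoromethanesulfonate, CC(C)(C)[Si](C)(C)OS(=O)(=O)C(F)(F)F
Why: Silyl triflate silylation of the hindered secondary alcohol (standard protection) masks C2–OH for the oxidation, organometallic and hydride steps and later keeps it from directing a reduction at C10.

Step 6
Reactants: 7 ethyl (2R,3S)-2-allyl-3-(tert-butyldimethylsilyloxy)-2,6-dimethyl-5-methylideneheptanoate
Product: 8 ethyl (2R,3S)-3-(tert-butyldimethylsilyloxy)-2,6-dimethyl-5-oxo-2-(2-oxoethyl)heptanoate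
Conditions: O3, pyridine (3 equiv), CH2Cl2, −78 °C
Reagents that add atoms: ozone, [O-][O+]=O
Why: Ozonolysis with pyridine-promoted reductive fragmentation of the carbonyl oxides should cleave the monosubstituted alkene to the C6 aldehyde and the 1,1-disubstituted alkene to the C4 isopropyl ketone in one operation, no stereocenter being involved.

Step 7
Reactants: 8 ethyl (2R,3S)-3-(tert-butyldimethylsilyloxy)-2,6-dimethyl-5-oxo-2-(2-oxoethyl)heptanoate
Product: 9 ethyl 5β-formyl-4β-hydroxy-4α-isopropyl-1α-methyl-2β-(tert-butyldimethylsilyloxy)cyclopentane-1β-carboxylate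
Conditions: (S)-proline (30 mol%), DMSO, rt
Reagents that add atoms: none
Why: Proline-catalysed intramolecular enolexo aldol addition (Hajos–Parrish/List type), in which only the aldehyde forms an enamine (at C5, its sole α-carbon) that adds to the C4 ketone in a 5-(enolexo)-exo-trig closure, should form ring B with isopropyl on the α face away from the β-silyloxy and β-ester groups (reversible addition, thermodynamic control) and the epimerisable formyl group β, trans to isopropyl and methyl.

Step 8
Reactants: 9 ethyl 5β-formyl-4β-hydroxy-4α-isopropyl-1α-methyl-2β-(tert-butyldimethylsilyloxy)cyclopentane-1β-carboxylate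
Product: 10 ethyl 4β-hydroxy-5β-(1-hydroxyethyl)-4α-isopropyl-1α-methyl-2β-(tert-butyldimethylsilyloxy)cyclopentane-1β-carboxylate (mixture at the new carbinol carbon)
Conditions: MeMgBr (2.5 equiv), THF, −78 °C; aqueous NH4Cl at −78 °C; crude product used at once
Reagents that add atoms: methylmagnesium bromide, C[Mg]Br
Why: Chemoselective Grignard addition to the aldehyde at low temperature (the neopentyl ester is spared, one equivalent is used up by the tertiary alcohol) brings in C7, and the new carbinol center is erased in the next step, which is run without delay to forestall lactonisation onto the cis ester.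

Step 9
Reactants: 10 ethyl 4β-hydroxy-5β-(1-hydroxyethyl)-4α-isopropyl-1α-methyl-2β-(tert-butyldimethylsilyloxy)cyclopentane-1β-carboxylate
Product: 11 ethyl 5β-acetyl-4β-hydroxy-4α-isopropyl-1α-methyl-2β-(tert-butyldimethylsilyloxy)cyclopentane-1β-carboxylate
Conditions: Dess–Martin periodinane, NaHCO3, CH2Cl2, 0 °C to rt
Reagents that add atoms: none
Why: Dess–Martin oxidation should convert the secondary alcohol into the methyl ketone while the tertiary alcohol and the silyl ether stay inert.

Step 10
Reactants: 11 ethyl 5β-acetyl-4β-hydroxy-4α-isopropyl-1α-methyl-2β-(tert-butyldimethylsilyloxy)cyclopentane-1β-carboxylate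
Product: 12 cis-fused bicyclic cyclopentane-1,3-dione (hexahydropentalene-1,3-dione skeleton) with ring A = C1–C10(=O)–C7H2–C6(=O)–C5 and ring B carrying 2β-OTBS, 4β-OH, 4α-isopropyl, 1α-methyl, 5α-H
Conditions: LiN(SiMe3)2 (LiHMDS, 3.2 equiv), THF, −78 to 0 °C; then 1 M HCl
Reagents that add atoms: none
Why: Intramolecular Claisen condensation (the γ-keto ester to cyclopentane-1,3-dione closure, 5-exo-trig) of the kinetic acetyl enolate onto the cis ester should form ring A, the β-diketonate being the thermodynamic sink that also shields the C4 aldolate from retro-aldol, and only the 5β-acetyl epimer can close so the ring fusion is cis.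

Step 11
Reactants: 12 cis-fused bicyclic cyclopentane-1,3-dione (ring A dione, 2β-OTBS, 4β-OH); 13 allene
Product: 15 2β-(tert-butyldimethylsilyloxy)-4β-hydroxydauc-8(14)-ene-6,10-dione, via cyclobutanol photoadduct 14 (not isolated)
Conditions: 13 (10 equiv), MeCN, hν (medium-pressure Hg lamp, Pyrex filter, λ > 290 nm), −40 °C; then rt
Reagents that add atoms: none
Why: De Mayo reaction: the enolised 1,3-dione of ring A (C6 ketone with C7=C10 enol, a β-hydroxy-enone chromophore) is excited to its triplet and adds allene stepwise through a 1,4-biradical, C7 bonding to the central allene carbon (which becomes C8) and C10 to a terminal carbon (C9), after which the strained β-hydroxy ketone 14 fragments by retro-aldol cleavage of the old C7–C10 bond. The closest known reaction types are the de Mayo two-carbon ring expansion of cyclopentane-1,3-diones to cycloheptane-1,4-diones and the head-to-head [2+2] photocycloaddition of cyclic enones to allene. Ring closure: the cyclobutane closes by biradical recombination as a four-membered ring cis-fused to ring A, and the seven-membered ring then arises by fragmentation of this bicyclo[3.2.0]heptane (ring expansion by two atoms), not by a direct seven-membered closure. No stereocenter is formed in 15 (C7 and C10 of 14 return to CH2 and C=O, so the face of addition is irrelevant), and C1, C2, C4 and C5 are spectators because C5 is not enolised under the neutral conditions. The selectivity needed is regiochemical, namely the central allene carbon must bond to C7, and this rests on the intrinsic head-to-head preference of allene (attack of the α-carbon on the central carbon gives an allyl radical), while enol regiochemistry needs no control because the C6-enol tautomer gives the same 8(14)-methylene-6,10-dione. Chemoselectivity rests on the enol being the only chromophore that absorbs strongly above 290 nm, and irradiation through Pyrex at low temperature should limit secondary photochemistry of the β,γ-unsaturated diketone product.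

Step 12
Reactants: 15 2β-(tert-butyldimethylsilyloxy)-4β-hydroxydauc-8(14)-ene-6,10-dione
Product: 16 2β-(tert-butyldimethylsilyloxy)-4β,6α-dihydroxydauc-8(14)-en-10-one
Conditions: Me4NBH(OAc)3, AcOH/MeCN 1:1, −30 °C
Reagents that add atoms: none
Why: Evans–Saksena hydroxyl-directed reduction, in which the tertiary C4–OH exchanges onto boron and delivers hydride through a six-membered transition state to the β face of the C6 ketone, should give the 1,3-anti (6α) alcohol, while the neopentyl C10 ketone, whose β-oxygen is silylated, is left alone at this temperature.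

Step 13
Reactants: 16 2β-(tert-butyldimethylsilyloxy)-4β,6α-dihydroxydauc-8(14)-en-10-one
Product: 17 2β-(tert-butyldimethylsilyloxy)-4β,6α-dihydroxydauc-8-en-10-one
Conditions: 1,8-diazabicyclo[5.4.0]undec-7-ene (DBU, 0.3 equiv), CH2Cl2, rt
Reagents that add atoms: none
Why: Base-catalysed isomerisation of the β,γ-unsaturated ketone through the C9 dienolate should move the exocyclic double bond into conjugation with the only remaining carbonyl, giving the endocyclic trisubstituted C8=C9 enone under thermodynamic control, since C6 is already a carbinol and no second conjugated isomer exists.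

Step 14
Reactants: 17 2β-(tert-butyldimethylsilyloxy)-4β,6α-dihydroxydauc-8-en-10-one
Product: 18 2β-(tert-butyldimethylsilyloxy)dauc-8-ene-4β,6α,10α-triol
Conditions: (3aR)-1-methyl-3,3-diphenyltetrahydro-1H,3H-pyrrolo[1,2-c][1,3,2]oxazaborole ((R)-Me-CBS, 0.3 equiv), catecholborane (3 equiv), toluene, −78 °C
Reagents that add atoms: none
Why: Corey–Bakshi–Shibata 1,2-reduction of the enone under catalyst control, with the quaternary C1 as the large and the C9 vinyl CH as the small substituent, should deliver hydride to the β face and give the 10α allylic alcohol.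

Step 15
Reactants: 18 2β-(tert-butyldimethylsilyloxy)dauc-8-ene-4β,6α,10α-triol
Product: 19 8α,9α-epoxy-2β-(tert-butyldimethylsilyloxy)daucane-4β,6α,10α-triol
Conditions: VO(acac)2 (5 mol%), tBuOOH, CH2Cl2, 0 °C to rt
Reagents that add atoms: tert-butyl hydroperoxide, CC(C)(C)OO
Why: Vanadium-catalysed hydroxyl-directed epoxidation (Sharpless conditions) should deliver the peroxide oxygen syn to the allylic C10–OH and the homoallylic C6–OH (both α), giving the 8α,9α-epoxide as is usual for cyclohept-2-enols.

Step 16
Reactants: 19 8α,9α-epoxy-2β-(tert-butyldimethylsilyloxy)daucane-4β,6α,10α-triol; 20 angelic acid (two equivalents are consumed, one per hydroxyl)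
Product: 21 6α,10α-bis(angeloyloxy)-8α,9α-epoxy-2β-(tert-butyldimethylsilyloxy)daucan-4β-ol
Conditions: 20 (4 equiv), 2,4,6-trichlorobenzoyl chloride (4 equiv), Et3N (5 equiv), toluene, rt; then 19, 80 °C
Reagents that add atoms: angelic acid (the second equivalent of 20), C/C=C(/C)C(=O)O
Why: Yamaguchi-type esterification through the angelic 2,4,6-trichlorobenzoic mixed anhydride (no DMAP, to keep the Z geometry) should acylate both secondary alcohols, each taking one angeloyl group from one molecule of the mixed anhydride, the tertiary C4–OH being unreactive and C2–OH silylated.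

Step 17
Reactants: 21 6α,10α-bis(angeloyloxy)-8α,9α-epoxy-2β-(tert-butyldimethylsilyloxy)daucan-4β-ol
Product: 22 (1R,2S,4S,5R,6R,8S,9R,10R)-6α,10α-bis(angeloyloxy)-8α,9α-epoxydaucane-2β,4β-diol (CNP0265715.2)
Conditions: HF·pyridine, pyridine, THF, 0 °C to rt
Reagents that add atoms: none
Why: Pyridine-buffered HF·pyridine desilylation should free C2–OH without opening the trisubstituted epoxide or moving or isomerising the angelates.

## Compound list

1 | ethyl (R)-4-chloro-3-hydroxybutanoate | CCOC(=O)C[C@@H](O)CCl | starting material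
2 | ethyl (R)-3,4-epoxybutanoate | CCOC(=O)C[C@@H]1CO1 | intermediate
3 | 2-bromo-3-methylbut-1-ene | CC(C)C(Br)=C | starting material
4 | ethyl (3S)-3-hydroxy-6-methyl-5-methylideneheptanoate | CCOC(=O)C[C@@H](O)CC(=C)C(C)C | intermediate
5 | ethyl (2S,3S)-2-allyl-3-hydroxy-6-methyl-5-methylideneheptanoate | CCOC(=O)[C@@H](CC=C)[C@@H](O)CC(=C)C(C)C | intermediate
6 | ethyl (2R,3S)-2-allyl-3-hydroxy-2,6-dimethyl-5-methylideneheptanoate | CCOC(=O)[C@@](CC=C)(C)[C@@H](O)CC(=C)C(C)C | intermediate
7 | ethyl (2R,3S)-2-allyl-3-(tert-butyldimethylsilyloxy)-2,6-dimethyl-5-methylideneheptanoate | CCOC(=O)[C@@](CC=C)(C)[C@@H](O[Si](C)(C)C(C)(C)C)CC(=C)C(C)C | intermediate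
8 | ethyl (2R,3S)-3-(tert-butyldimethylsilyloxy)-2,6-dimethyl-5-oxo-2-(2-oxoethyl)heptanoate | CCOC(=O)[C@@](CC=O)(C)[C@@H](O[Si](C)(C)C(C)(C)C)CC(=O)C(C)C | intermediate
9 | ethyl 5β-formyl-4β-hydroxy-4α-isopropyl-1α-methyl-2β-(tert-butyldimethylsilyloxy)cyclopentane-1β-carboxylate | CCOC(=O)[C@@]1(C)[C@@H](O[Si](C)(C)C(C)(C)C)C[C@](O)(C(C)C)[C@H]1C=O | intermediate
10 | ethyl 4β-hydroxy-5β-(1-hydroxyethyl)-4α-isopropyl-1α-methyl-2β-(tert-butyldimethylsilyloxy)cyclopentane-1β-carboxylate (carbinol epimers) | CCOC(=O)[C@@]1(C)[C@@H](O[Si](C)(C)C(C)(C)C)C[C@](O)(C(C)C)[C@H]1C(C)O | intermediate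
11 | ethyl 5β-acetyl-4β-hydroxy-4α-isopropyl-1α-methyl-2β-(tert-butyldimethylsilyloxy)cyclopentane-1β-carboxylate | CCOC(=O)[C@@]1(C)[C@@H](O[Si](C)(C)C(C)(C)C)C[C@](O)(C(C)C)[C@H]1C(C)=O | intermediate
12 | cis-fused bicyclic cyclopentane-1,3-dione, hexahydropentalene-1,3-dione skeleton (ring A C1–C10(=O)–C7H2–C6(=O)–C5; 2β-OTBS, 4β-OH, 4α-isopropyl, 1α-methyl, 5α-H; drawn as diketone, present as enol) | O=C1CC(=O)[C@@]2(C)[C@@H](O[Si](C)(C)C(C)(C)C)C[C@](O)(C(C)C)[C@@H]12 | intermediate
13 | allene (propa-1,2-diene) | C=C=C | starting material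
14 | cyclobutanol photoadduct (C7–C8 and C9–C10 bonded, C8 methylidene, C10–OH, C6 ketone; cyclobutane drawn on the α face) | O=C1[C@@H]3C(=C)C[C@]3(O)[C@@]2(C)[C@@H](O[Si](C)(C)C(C)(C)C)C[C@](O)(C(C)C)[C@@H]12 | intermediate (not isolated)
15 | 2β-(tert-butyldimethylsilyloxy)-4β-hydroxydauc-8(14)-ene-6,10-dione | O=C1CC(=C)CC(=O)[C@@]2(C)[C@@H](O[Si](C)(C)C(C)(C)C)C[C@](O)(C(C)C)[C@@H]12 | intermediate
16 | 2β-(tert-butyldimethylsilyloxy)-4β,6α-dihydroxydauc-8(14)-en-10-one | O[C@@H]1CC(=C)CC(=O)[C@@]2(C)[C@@H](O[Si](C)(C)C(C)(C)C)C[C@](O)(C(C)C)[C@@H]12 | intermediate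
17 | 2β-(tert-butyldimethylsilyloxy)-4β,6α-dihydroxydauc-8-en-10-one | O[C@@H]1CC(C)=CC(=O)[C@@]2(C)[C@@H](O[Si](C)(C)C(C)(C)C)C[C@](O)(C(C)C)[C@@H]12 | intermediate
18 | 2β-(tert-butyldimethylsilyloxy)dauc-8-ene-4β,6α,10α-triol | O[C@@H]1CC(C)=C[C@H](O)[C@@]2(C)[C@@H](O[Si](C)(C)C(C)(C)C)C[C@](O)(C(C)C)[C@@H]12 | intermediate
19 | 8α,9α-epoxy-2β-(tert-butyldimethylsilyloxy)daucane-4β,6α,10α-triol | O[C@@H]1C[C@]2(C)O[C@@H]2[C@H](O)[C@@]2(C)[C@@H](O[Si](C)(C)C(C)(C)C)C[C@](O)(C(C)C)[C@@H]12 | intermediate
20 | angelic acid ((Z)-2-methylbut-2-enoic acid) | C/C=C(/C)C(=O)O | starting material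
21 | 6α,10α-bis(angeloyloxy)-8α,9α-epoxy-2β-(tert-butyldimethylsilyloxy)daucan-4β-ol | C/C=C(/C)C(=O)O[C@@H]1C[C@]2(C)O[C@@H]2[C@H](OC(=O)/C(C)=C\C)[C@@]2(C)[C@@H](O[Si](C)(C)C(C)(C)C)C[C@](O)(C(C)C)[C@@H]12 | intermediate
22 | (1R,2S,4S,5R,6R,8S,9R,10R)-6α,10α-bis(angeloyloxy)-8α,9α-epoxydaucane-2β,4β-diol | C/C=C(/C)C(=O)O[C@@H]1C[C@]2(C)O[C@@H]2[C@H](OC(=O)/C(C)=C\C)[C@@]2(C)[C@@H](O)C[C@](O)(C(C)C)[C@@H]12 | target

## Step count and risks

Total step count: 17. Longest linear sequence: 17 steps (from 1).

**Step 7 (ring B aldol).** The enamine may add only slowly to the hindered isopropyl ketone, the aldol may dehydrate to the enal, or the facial selectivity at C4 may be poor. The fallback sets out from 8 and comes back at 9. The aldehyde alone is converted into its dimethyl acetal (HC(OMe)3, MeOH, pyridinium p-toluenesulfonate, 0 °C), giving ethyl (2R,3S)-3-(tert-butyldimethylsilyloxy)-2-(2,2-dimethoxyethyl)-2,6-dimethyl-5-oxoheptanoate F1. Loss of one methoxy group (TMSOTf, iPr2NEt, CH2Cl2, −20 °C) gives the methyl enol ether ethyl (2R,3S)-3-(tert-butyldimethylsilyloxy)-2-(2-methoxyethenyl)-2,6-dimethyl-5-oxoheptanoate F2. TiCl4 (CH2Cl2, −78 °C, then aqueous work-up) then closes ring B by a Lewis-acid-mediated Mukaiyama-type addition of the enol ether to the ketone and returns 9.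

**Step 14 (C10 reduction).** The substrate bias of the β-silyloxy side may oppose catalyst control and give poor facial selectivity. The fallback sets out from 17 and comes back at 22, using hydride delivery from the C2 oxygen instead of a chiral catalyst. Desilylation (HF·pyridine) gives 2β,4β,6α-trihydroxydauc-8-en-10-one F3. An Evans–Tishchenko reduction (acetaldehyde, SmI2 15 mol%, THF, −10 °C) delivers hydride from the C2 hemiacetal to the β face of C10 and leaves C2 as its acetate, giving 2β-acetoxydauc-8-ene-4β,6α,10α-triol F4. VO(acac)2/tBuOOH gives 2β-acetoxy-8α,9α-epoxydaucane-4β,6α,10α-triol F5. Bis-angeloylation under the conditions of step 16 gives 2β-acetoxy-6α,10α-bis(angeloyloxy)-8α,9α-epoxydaucan-4β-ol F6. Selective methanolysis of the acetate (K2CO3, MeOH, 0 °C) gives 22.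

**Step 16 (bis-angeloylation).** Acylation of the hindered C10 hydroxyl (flanked by the quaternary C1 and the epoxide) may stay incomplete, and the angeloyl group may isomerise from Z to E on forcing. The fallback sets out from 19 and comes back at 21, building the Z-olefins on the substrate. Both alcohols are esterified with 2-[bis(2,2,2-trifluoroethoxy)phosphoryl]propanoic acid (EDC, DMAP, CH2Cl2) to give the 6α,10α-bis{2-[bis(2,2,2-trifluoroethoxy)phosphoryl]propanoate} of 19, F7. A double Still–Gennari olefination (KN(SiMe3)2, 18-crown-6, acetaldehyde, THF, −78 °C) then forms both (Z)-2-methylbut-2-enoates and gives 21.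

Further compounds
F1 | step 7 | ethyl (2R,3S)-3-(tert-butyldimethylsilyloxy)-2-(2,2-dimethoxyethyl)-2,6-dimethyl-5-oxoheptanoate | CCOC(=O)[C@@](CC(OC)OC)(C)[C@@H](O[Si](C)(C)C(C)(C)C)CC(=O)C(C)C
F2 | step 7 | ethyl (2R,3S)-3-(tert-butyldimethylsilyloxy)-2-(2-methoxyethenyl)-2,6-dimethyl-5-oxoheptanoate | CCOC(=O)[C@@](C=COC)(C)[C@@H](O[Si](C)(C)C(C)(C)C)CC(=O)C(C)C
F3 | step 14 | 2β,4β,6α-trihydroxydauc-8-en-10-one | O[C@@H]1CC(C)=CC(=O)[C@@]2(C)[C@@H](O)C[C@](O)(C(C)C)[C@@H]12
F4 | step 14 | 2β-acetoxydauc-8-ene-4β,6α,10α-triol | O[C@@H]1CC(C)=C[C@H](O)[C@@]2(C)[C@@H](OC(C)=O)C[C@](O)(C(C)C)[C@@H]12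
F5 | step 14 | 2β-acetoxy-8α,9α-epoxydaucane-4β,6α,10α-triol | O[C@@H]1C[C@]2(C)O[C@@H]2[C@H](O)[C@@]2(C)[C@@H](OC(C)=O)C[C@](O)(C(C)C)[C@@H]12
F6 | step 14 | 2β-acetoxy-6α,10α-bis(angeloyloxy)-8α,9α-epoxydaucan-4β-ol | C/C=C(/C)C(=O)O[C@@H]1C[C@]2(C)O[C@@H]2[C@H](OC(=O)/C(C)=C\C)[C@@]2(C)[C@@H](OC(C)=O)C[C@](O)(C(C)C)[C@@H]12
F7 | step 16 | 6α,10α-bis{2-[bis(2,2,2-trifluoroethoxy)phosphoryl]propanoate} of 19 | CC(C(=O)O[C@@H]1C[C@]2(C)O[C@@H]2[C@H](OC(=O)C(C)P(=O)(OCC(F)(F)F)OCC(F)(F)F)[C@@]2(C)[C@@H](O[Si](C)(C)C(C)(C)C)C[C@](O)(C(C)C)[C@@H]12)P(=O)(OCC(F)(F)F)OCC(F)(F)F
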